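**Assumption and conventions.** The target is taken as the (2R,3S)-trans enantiomer, COc1cc([C@@H]2Oc3c(OC)cc(/C=C/C=O)cc3[C@H]2CO)ccc1O. Compounds 1, 7, 10, 17 and the reagents on the "Reagents that add atoms" lines are purchased. TIPS = tri(propan-2-yl)silyl, MOM = methoxymethyl. The dihydrobenzofuran locants O1, C2, C3, C3a, C4–C7, C7a are used for all intermediates. Ring A is the pendant guaiacyl ring, ring B the benzo ring, ring C the dihydrofuran ring.

## The problem

Balanophonin 29 is a 2-aryl-3-hydroxymethyl-2,3-dihydrobenzofuran. Ring C is fused to ring B through C3a–C7a and carries ring A on C2; ring B bears a methoxy group on C7 and an (E)-propenal on C5. C2 (R) and C3 (S) are vicinal and trans, and only one enantiomer is wanted. In an open chain the two centres can be set together: a syn relation between the C2 oxygen and the C3 substituent that becomes C3a turns into trans once ring C closes. In the finished ring C3 can steer C2, because trans is the stable arrangement, but C2 cannot steer C3. C2 is a benzylic ether para to the ring A phenolic oxygen, so acids and strong Lewis acids can ionise it. The ring A phenol must stay masked until the end and must be told apart from the C7 oxygen, which has to be methylated. The enal is both aldehyde and Michael acceptor and will not survive hydride, organolithium or fluoride steps, so it has to come last. The enabling feature is the substitution of ring B: oxygen on the adjacent carbons C7a and C7, carbon on C3a and C5. That is the pattern of a benzene ring assembled from a 2,4-disubstituted furan (its carbons become C3a, C4, C5, C6 and its oxygen the C7 hydroxyl) and an alkynyl ether (its carbons become C7a and C7).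

## Retrosynthesis

**29 back to 26.** The last step only frees the ring A phenol from MOM ether 28. The enal of 28 is cut at its C=C bond to aldehyde 27 and a two-carbon ylide. A Heck disconnection at a C5 halide was set aside because a halogen on the furan would not survive the butyllithium step further back. Aldehyde 27 comes from diol 26 by benzylic oxidation, which needs no protection of the saturated C3 hydroxymethyl group.

**26 back to 24.** Diol 26 is the doubly desilylated form of methyl ether 25, and 25 is the O-methyl derivative of phenol 24. In 24 the C7 hydroxyl is the only free OH, so the two phenolic oxygens are differentiated without extra steps.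

**24 back to 21 (key cut).** Cutting C3a–C7a and C6–C7 removes rings B and C together and leads to the acyclic alkynyl ether 21, in which a furan and an O–C≡CH unit are joined by the C3–C2–O1 chain. The neighbouring cuts were weighed against it. Cutting O1–C2 keeps ring B as a bought arene but then needs a separate oxygenation pattern and a C5 handle on that arene. Cutting C2–C3 in the ring gives no stereocontrol. The furan–yne cut delivers the C7 oxygen as a free phenol, ready for methylation. The forward reaction must choose the furan over ring A as nucleophile, open the arene oxide toward C7, and run cold enough that the benzylic alkynyl ether survives. The stereocentres are spectators.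

**21 back to 16 and 17.** The O1–C7a bond is cut to the secondary benzylic alcohol 16 and trichloroethylene 17, which supplies both alkyne carbons. The C2–O bond is never broken, so the configuration of 16 is carried into 21. The primary alcohol of 16 is masked as a TIPS ether because the route passes through a potassium alkoxide, where a smaller silyl group could migrate.

**16 back to 9 and 11.** Alcohol 16 is the monosilylated form of diol 15, the reduction product of aldol adduct 14. Cutting C2–C3 of 14 gives the furylacetyl oxazolidinone 9 and MOM-vanillin 11. An auxiliary-controlled boron syn-aldol makes both stereocentres in one step with a predictable sense, and the syn adduct is the one that maps onto the trans ring. The alternative of building C2 later by reduction of a ketone would leave C3 epimerisable next to a carbonyl.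

**9 back to 1 and 7.** Imide 9 is the N-acyl derivative of auxiliary 7 and acid 6. Acid 6 comes from nitrile 5, the one-carbon homologue of aldehyde 3. Aldehyde 3 is the silyl ether of 2, obtained from 4-bromofuran-2-carbaldehyde 1 by replacing bromine with a hydroxymethyl group. Starting from 1 fixes the 2,4-pattern of the furan, which direct substitution of a 3-substituted furan would not guarantee.

**11 back to 10.** Aldehyde 11 is vanillin 10 with its phenol protected as the MOM ether.

## Roads not taken

**Alternative 1:** The cut is at C2–aryl and C3–CH2O on an intact benzofuran. The benzofuran-2-yl pinacol boronate A2 (5-bromo, 7-methoxy) would be combined with a lithiated, silyl-protected guaiacol unit to give a boron ate complex. A silyloxymethyl chloride, ionised by a chiral thiourea, would attack C3 and trigger anti 1,2-migration of the aryl group from boron to C2, giving the trans 2-boryl-dihydrobenzofuran A1. Stereoretentive protodeboronation and a Heck reaction at C5 would finish.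
- Merits: three components, two C–C bonds and both stereocentres in one step, ring B bought intact, and a C5 bromide that accepts the enal directly. It is clearly shorter and more convergent than the chosen plan.
- Weak points: the absolute configuration rests on an anion-binding catalyst whose electrophile meets an anionic, lithium-paired nucleophile, so a racemic background reaction is likely. Benzofuran C3 is a weaker nucleophile than the indole systems where such shifts are established. The aryl bromide of A2 is exposed to an aryllithium. C2 of A1 is a tertiary benzylic α-oxy boronate whose protodeboronation must be fully stereoretentive.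
- Comparison: against the shorter route, the chosen plan offers an aldol of proven facial sense and a key step that carries no stereochemical load.

**Alternative 2:** The cut is at C3–C3a, and the retron is the six-membered (2R)-flavanone A4. PhI(OAc)2 and H2SO4 in trimethyl orthoformate would convert A4 into its α-iodanyl ketal. The ring B carbon would migrate from the ketal carbon to C3, contracting the ring and leaving the former carbonyl carbon as the methyl ester of trans-dihydrobenzofuran A3.
- Merits: the ring contraction is established on flavanones, is trans-selective, uses the C2 centre to set C3, and starts from a chalcone-type skeleton with both aryl rings in place. The C5 bromide again allows a Heck reaction. It is shorter than the chosen plan and has precedent on this very ring system.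
- Weak points: a flavanone with a para-oxygenated 2-aryl group racemises by reversible ring opening to the chalcone, and strong acid promotes this. The electron-rich 2-aryl group competes as the migrating group, which is why a deactivating pivalate is needed. Making A4 as one enantiomer is a separate asymmetric problem. The ester must still be reduced.
- Comparison: the chosen plan is longer but its stereocentres come from a stoichiometric auxiliary and meet no strong protic acid before the last, mild step.

**Alternative 3:** The cut is at C3a–C4 and C7–C7a, with ring B built on a preformed lactone. The trans lactone A6 would be converted into its silyl ketene acetal A7 and heated with methyl 3-bromocoumalate A8. Inverse-demand [4+2] cycloaddition, loss of CO2 and loss of silanol would give the aromatic ester A5.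
- Merits: pyrone cycloaddition with CO2 extrusion is a dependable benzannulation, and the stereocentres sit on a robust lactone. No labile alkynyl ether is involved; in robustness of intermediates this road is better.
- Weak points: C7 arrives as a bromide and needs a late C–O coupling next to O1 to become the methoxy group. C5 arrives as an ester and needs reduction, oxidation and olefination. The lactone requires the same two stereocentres to be made first, so nothing is saved there. The regiochemistry of the cycloaddition decides where the bromine ends up.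
- Comparison: overall length is comparable. The chosen plan delivers the C7 oxygen directly and spends fewer steps on functional-group exchange after ring formation, at the price of a more delicate key intermediate.

Key step: step 11

## Route

Step 1
Reactants: 1 4-bromofuran-2-carbaldehyde
Product: 2 4-(hydroxymethyl)furan-2-carbaldehyde
Conditions: Bu3SnCH2OH, Pd(PPh3)4 (5 mol %), 1,4-dioxane, 90 °C
Reagents that add atoms: (tributylstannyl)methanol, CCCC[Sn](CCCC)(CCCC)CO
Why: Stille coupling; oxidative addition of the C4–Br bond to zerovalent palladium and hydroxymethyl transfer from tin is an established hydroxymethylation of (hetero)aryl bromides, the neutral conditions spare the aldehyde, and the 2,4-pattern of the furan is fixed from the start.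

Step 2
Reactants: 2 4-(hydroxymethyl)furan-2-carbaldehyde
Product: 3 4-[(TIPS-oxy)methyl]furan-2-carbaldehyde
Conditions: TIPSCl, imidazole, DMF, 20 °C
Reagents that add atoms: chlorotri(propan-2-yl)silane, CC(C)[Si](Cl)(C(C)C)C(C)C
Why: Standard silylation of a primary alcohol; TIPS is chosen because it has to pass aqueous KOH (step 4) and KH and n-BuLi (step 10).

Step 3
Reactants: 3 4-[(TIPS-oxy)methyl]furan-2-carbaldehyde
Product: 5 2-{4-[(TIPS-oxy)methyl]furan-2-yl}acetonitrile, via tosylvinyl formamide 4 (not isolated)
Conditions: TosMIC, KOt-Bu, DME, –50 °C; then MeOH, 65 °C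
Reagents that add atoms: 1-(isocyanomethylsulfonyl)-4-methylbenzene (TosMIC), Cc1ccc(cc1)S(=O)(=O)C[N+]#[C-]
Why: van Leusen reductive cyanation; the TosMIC anion adds to the aldehyde, the adduct cyclises to a 4-tosyloxazoline and ring-opens to formamide 4 at low temperature, where elimination to the oxazole is suppressed, and methanolysis then removes the formyl group and expels sulfinate to give the one-carbon-extended nitrile.

Step 4
Reactants: 5 2-{4-[(TIPS-oxy)methyl]furan-2-yl}acetonitrile
Product: 6 2-{4-[(TIPS-oxy)methyl]furan-2-yl}acetic acid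
Conditions: KOH, EtOH/H2O, 80 °C; then 1 M HCl to pH 4, 0 °C
Reagents that add atoms: potassium hydroxide, [K+].[OH-]; water, O
Why: Alkaline hydrolysis of an arylacetonitrile; the TIPS ether is the most base-stable common silyl ether, and brief cold acidification spares it and the furan.

Step 5
Reactants: 6 2-{4-[(TIPS-oxy)methyl]furan-2-yl}acetic acid; 7 (4R)-4-benzyl-1,3-oxazolidin-2-one
Product: 9 (4R)-4-benzyl-3-(2-{4-[(TIPS-oxy)methyl]furan-2-yl}acetyl)-1,3-oxazolidin-2-one, via mixed pivalic anhydride 8 (not isolated)
Conditions: t-BuCOCl, Et3N, THF, –20 °C; then 7, LiCl, –20 → 20 °C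
Reagents that add atoms: none
Why: N-acylation of the oxazolidinone through the mixed anhydride under LiCl/Et3N activation, which avoids a strong base next to the acidic furylacetyl CH2; the auxiliary stereocentre is untouched.

Step 6
Reactants: 10 vanillin (4-hydroxy-3-methoxybenzaldehyde)
Product: 11 3-methoxy-4-(methoxymethoxy)benzaldehyde
Conditions: MOMCl, i-Pr2NEt, CH2Cl2, 0 → 20 °C
Reagents that add atoms: chloro(methoxy)methane, COCCl
Why: O-alkylation of the phenol to its MOM acetal; MOM survives boron triflate, hydride, KH, n-BuLi, cationic gold and fluoride and is removed last with dilute acid.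

Step 7
Reactants: 9 (4R)-4-benzyl-3-(2-{4-[(TIPS-oxy)methyl]furan-2-yl}acetyl)-1,3-oxazolidin-2-one; 11 3-methoxy-4-(methoxymethoxy)benzaldehyde
Product: 14 (4R)-4-benzyl-3-[(2S,3R)-3-hydroxy-3-[3-methoxy-4-(methoxymethoxy)phenyl]-2-{4-[(TIPS-oxy)methyl]furan-2-yl}propanoyl]-1,3-oxazolidin-2-one, via boron enolate 12 (not isolated), via boron aldolate 13 (not isolated)
Conditions: Bu2BOTf, i-Pr2NEt, CH2Cl2, –78 → 0 °C; 11, –78 → –20 °C; pH 7 buffer, MeOH, H2O2, 0 °C
Reagents that add atoms: none
Why: Evans boron syn-aldol; the (Z)-enolate 12 reacts through a closed chair transition state with the oxazolidinone carbonyl turned away from the enolate oxygen, so the aldehyde meets the face opposite the benzyl group, and the (R)-auxiliary thereby sets (2S,3R), which is C3 (S) and C2 (R) of the target in a syn relation.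

Step 8
Reactants: 14 the syn-aldol adduct
Product: 15 (1R,2S)-1-[3-methoxy-4-(methoxymethoxy)phenyl]-2-{4-[(TIPS-oxy)methyl]furan-2-yl}propane-1,3-diol
Conditions: LiBH4, MeOH (1 equiv), THF, 0 °C
Reagents that add atoms: none
Why: Reductive cleavage of the N-acyl oxazolidinone at the exocyclic carbonyl; immediate reduction removes the acidic α-furyl carbonyl position and with it the risk of epimerisation or retro-aldol.

Step 9
Reactants: 15 the 1,3-diol
Product: 16 (1R,2S)-1-[3-methoxy-4-(methoxymethoxy)phenyl]-3-(TIPS-oxy)-2-{4-[(TIPS-oxy)methyl]furan-2-yl}propan-1-ol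
Conditions: TIPSCl, imidazole, DMF, 0 → 20 °C
Reagents that add atoms: chlorotri(propan-2-yl)silane, CC(C)[Si](Cl)(C(C)C)C(C)C
Why: Selective silylation of the primary over the secondary benzylic alcohol by a bulky silyl chloride; TIPS is used here because it resists O-to-O silyl migration when the neighbouring alkoxide is formed with KH in step 10.

Step 10
Reactants: 16 the secondary benzylic alcohol; 17 trichloroethylene
Product: 21 (1R,2S)-1-(ethynyloxy)-1-[3-methoxy-4-(methoxymethoxy)phenyl]-3-(TIPS-oxy)-2-{4-[(TIPS-oxy)methyl]furan-2-yl}propane, via dichlorovinyl ether 18 (not isolated), via chloroethynyl ether 19 (not isolated), via lithium acetylide 20 (not isolated)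
Conditions: KH, THF, 0 °C; 17, –40 → 20 °C; n-BuLi (3 equiv), –78 → –40 °C; MeOH, –78 °C
Reagents that add atoms: none
Why: Alkynyl ether synthesis from an alcohol and trichloroethylene; the potassium alkoxide dehydrochlorinates 17 to dichloroethyne and adds to it to give the (E)-1,2-dichlorovinyl ether 18, n-BuLi eliminates HCl to 19 and exchanges chlorine for lithium to give 20, and cold methanol protonates it; the C2–O bond is never broken, so both stereocentres are retained, and 21 is kept at or below 0 °C and used at once.

Step 11
Reactants: 21 the syn alkynyl ether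
Product: 24 (2R,3S)-2-[3-methoxy-4-(methoxymethoxy)phenyl]-3,5-bis[(TIPS-oxy)methyl]-2,3-dihydro-1-benzofuran-7-ol, via oxepine 22 (not isolated), via arene oxide 23 (not isolated)
Conditions: Ph3PAuNTf2 (2 mol %), CH2Cl2, 4 Å molecular sieves, –20 → 0 °C
Reagents that add atoms: none
Why: This is the gold-catalysed furan–yne phenol synthesis, known for 2-(furan-2-yl)ethyl ethynyl ethers, which give 7-hydroxy-2,3-dihydrobenzofurans; here the same tether carries the two stereocentres. Cationic monovalent gold coordinates the alkynyl ether and makes its oxygen-bearing carbon (future C7a) electrophilic; the furan attacks through its tether-bearing carbon (future C3a) in a 5-exo-dig closure of ring C and gives a cyclopropyl gold carbene. Opening of the cyclopropane and of the furan C–O bond gives a (Z)-dienal gold carbene, whose aldehyde oxygen adds to the carbene carbon to give oxepine 22 with release of the catalyst; 6π-disrotatory electrocyclisation to arene oxide 23 forms C6–C7 and so closes ring B. The oxide opens at C6 because the resulting pentadienyl cation places charge on C7a next to O1, so the oxygen stays on C7 and proton loss gives phenol 24 with the hydroxyl ortho to O1. No stereocentre is formed: C2 and C3 lie in the tether, are not touched, and their syn relation in 21 becomes the trans relation in 24. The step needs the furan, not ring A, to act as nucleophile, which is secured by its much higher nucleophilicity and by the five-membered transition state that brings it to C7a. It also needs the benzylic C2–O1 bond to survive activation, which is why low temperature, a weakly polar non-coordinating solvent, sieves and a low catalyst loading are specified.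

Step 12
Reactants: 24 the C7 phenol
Product: 25 (2R,3S)-7-methoxy-2-[3-methoxy-4-(methoxymethoxy)phenyl]-3,5-bis[(TIPS-oxy)methyl]-2,3-dihydro-1-benzofuran
Conditions: MeI, K2CO3, acetone, 20 °C
Reagents that add atoms: iodomethane, CI
Why: Williamson methylation of the only free hydroxyl, the ring A phenol still being a MOM ether; the mild carbonate base affects neither the silyl ethers nor the stereocentres.

Step 13
Reactants: 25 the bis-TIPS ether
Product: 26 [(2R,3S)-3-(hydroxymethyl)-7-methoxy-2-[3-methoxy-4-(methoxymethoxy)phenyl]-2,3-dihydro-1-benzofuran-5-yl]methanol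
Conditions: Bu4NF, THF, 0 → 20 °C
Reagents that add atoms: none
Why: Fluoride cleavage of both TIPS ethers in one operation; the MOM acetal and the aryl ethers are inert.

Step 14
Reactants: 26 the diol
Product: 27 (2R,3S)-3-(hydroxymethyl)-7-methoxy-2-[3-methoxy-4-(methoxymethoxy)phenyl]-2,3-dihydro-1-benzofuran-5-carbaldehyde
Conditions: MnO2, CH2Cl2, 20 °C
Reagents that add atoms: none
Why: MnO2 oxidises benzylic alcohols and leaves saturated primary alcohols, so only the C5 hydroxymethyl group becomes the aldehyde.

Step 15
Reactants: 27 the C5 aldehyde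
Product: 28 (2E)-3-[(2R,3S)-3-(hydroxymethyl)-7-methoxy-2-[3-methoxy-4-(methoxymethoxy)phenyl]-2,3-dihydro-1-benzofuran-5-yl]prop-2-enal
Conditions: Ph3P=CHCHO (1.2 equiv), toluene, 80 °C
Reagents that add atoms: (triphenylphosphoranylidene)acetaldehyde, O=CC=P(c1ccccc1)(c1ccccc1)c1ccccc1
Why: Wittig olefination with the stabilised formylmethylene ylide, which gives the (E)-enal; the free primary alcohol does not interfere and only a slight excess of ylide is used to limit a second homologation.

Step 16
Reactants: 28 the MOM-protected enal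
Product: 29 balanophonin, (2E)-3-[(2R,3S)-2-(4-hydroxy-3-methoxyphenyl)-3-(hydroxymethyl)-7-methoxy-2,3-dihydro-1-benzofuran-5-yl]prop-2-enal
Conditions: 3 M HCl (aq), THF, 40 °C
Reagents that add atoms: none
Why: Acid hydrolysis of the aryl MOM acetal in aqueous THF, with no alcohol present that could add to the enal; C3 cannot epimerise and trans is the stable arrangement, so even transient ionisation at C2 would return the same diastereomer.

## Compound list

1 | 4-bromofuran-2-carbaldehyde | O=Cc1cc(Br)co1 | starting material
2 | 4-(hydroxymethyl)furan-2-carbaldehyde | O=Cc1cc(CO)co1 | intermediate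
3 | 4-[(TIPS-oxy)methyl]furan-2-carbaldehyde | O=Cc1cc(CO[Si](C(C)C)(C(C)C)C(C)C)co1 | intermediate
4 | N-[2-{4-[(TIPS-oxy)methyl]furan-2-yl}-1-(4-methylbenzenesulfonyl)ethenyl]formamide (alkene geometry not defined) | O=CNC(=Cc1cc(CO[Si](C(C)C)(C(C)C)C(C)C)co1)S(=O)(=O)c1ccc(C)cc1 | intermediate (not isolated)
5 | 2-{4-[(TIPS-oxy)methyl]furan-2-yl}acetonitrile | N#CCc1cc(CO[Si](C(C)C)(C(C)C)C(C)C)co1 | intermediate
6 | 2-{4-[(TIPS-oxy)methyl]furan-2-yl}acetic acid | OC(=O)Cc1cc(CO[Si](C(C)C)(C(C)C)C(C)C)co1 | intermediate
7 | (4R)-4-benzyl-1,3-oxazolidin-2-one | O=C1OC[C@@H](Cc2ccccc2)N1 | starting material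
8 | 2,2-dimethylpropanoic 2-{4-[(TIPS-oxy)methyl]furan-2-yl}acetic anhydride | CC(C)(C)C(=O)OC(=O)Cc1cc(CO[Si](C(C)C)(C(C)C)C(C)C)co1 | intermediate (not isolated)
9 | (4R)-4-benzyl-3-(2-{4-[(TIPS-oxy)methyl]furan-2-yl}acetyl)-1,3-oxazolidin-2-one | O=C(Cc1cc(CO[Si](C(C)C)(C(C)C)C(C)C)co1)N1C(=O)OC[C@H]1Cc1ccccc1 | intermediate
10 | vanillin | COc1cc(C=O)ccc1O | starting material
11 | 3-methoxy-4-(methoxymethoxy)benzaldehyde | COCOc1ccc(C=O)cc1OC | intermediate
12 | (Z)-dibutylboron enolate of 9 | CCCCB(CCCC)O/C(=C\c1cc(CO[Si](C(C)C)(C(C)C)C(C)C)co1)N1C(=O)OC[C@H]1Cc1ccccc1 | intermediate (not isolated)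
13 | O-dibutylboryl derivative of 14 (boron aldolate) | COCOc1ccc(cc1OC)[C@H](OB(CCCC)CCCC)[C@H](C(=O)N1C(=O)OC[C@H]1Cc1ccccc1)c1cc(CO[Si](C(C)C)(C(C)C)C(C)C)co1 | intermediate (not isolated)
14 | (4R)-4-benzyl-3-[(2S,3R)-3-hydroxy-3-[3-methoxy-4-(methoxymethoxy)phenyl]-2-{4-[(TIPS-oxy)methyl]furan-2-yl}propanoyl]-1,3-oxazolidin-2-one | COCOc1ccc(cc1OC)[C@H](O)[C@H](C(=O)N1C(=O)OC[C@H]1Cc1ccccc1)c1cc(CO[Si](C(C)C)(C(C)C)C(C)C)co1 | intermediate
15 | (1R,2S)-1-[3-methoxy-4-(methoxymethoxy)phenyl]-2-{4-[(TIPS-oxy)methyl]furan-2-yl}propane-1,3-diol | COCOc1ccc(cc1OC)[C@H](O)[C@H](CO)c1cc(CO[Si](C(C)C)(C(C)C)C(C)C)co1 | intermediate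
16 | (1R,2S)-1-[3-methoxy-4-(methoxymethoxy)phenyl]-3-(TIPS-oxy)-2-{4-[(TIPS-oxy)methyl]furan-2-yl}propan-1-ol | COCOc1ccc(cc1OC)[C@H](O)[C@H](CO[Si](C(C)C)(C(C)C)C(C)C)c1cc(CO[Si](C(C)C)(C(C)C)C(C)C)co1 | intermediate
17 | trichloroethylene | ClC=C(Cl)Cl | starting material
18 | (E)-1,2-dichloroethenyl ether of 16 | COCOc1ccc(cc1OC)[C@H](O/C(Cl)=C\Cl)[C@H](CO[Si](C(C)C)(C(C)C)C(C)C)c1cc(CO[Si](C(C)C)(C(C)C)C(C)C)co1 | intermediate (not isolated)
19 | chloroethynyl ether of 16 | COCOc1ccc(cc1OC)[C@H](OC#CCl)[C@H](CO[Si](C(C)C)(C(C)C)C(C)C)c1cc(CO[Si](C(C)C)(C(C)C)C(C)C)co1 | intermediate (not isolated)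
20 | lithium acetylide of 21 | COCOc1ccc(cc1OC)[C@H](OC#C[Li])[C@H](CO[Si](C(C)C)(C(C)C)C(C)C)c1cc(CO[Si](C(C)C)(C(C)C)C(C)C)co1 | intermediate (not isolated)
21 | (1R,2S)-1-(ethynyloxy)-1-[3-methoxy-4-(methoxymethoxy)phenyl]-3-(TIPS-oxy)-2-{4-[(TIPS-oxy)methyl]furan-2-yl}propane | COCOc1ccc(cc1OC)[C@H](OC#C)[C@H](CO[Si](C(C)C)(C(C)C)C(C)C)c1cc(CO[Si](C(C)C)(C(C)C)C(C)C)co1 | intermediate
22 | (2R,3S)-2-[3-methoxy-4-(methoxymethoxy)phenyl]-3,5-bis[(TIPS-oxy)methyl]-2,3-dihydrofuro[2,3-c]oxepine (oxepine oxygen between the later C6 and C7; CH2O-TIPS on the later C5) | COCOc1ccc(cc1OC)[C@@H]1OC2=COC=C(CO[Si](C(C)C)(C(C)C)C(C)C)C=C2[C@H]1CO[Si](C(C)C)(C(C)C)C(C)C | intermediate (not isolated)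
23 | 6,7-epoxide (arene oxide) of the 2,3,6,7-tetrahydro-1-benzofuran, (2R,3S), valence tautomer of 22 | COCOc1ccc(cc1OC)[C@@H]1OC2=C(C=C(CO[Si](C(C)C)(C(C)C)C(C)C)C3OC23)[C@H]1CO[Si](C(C)C)(C(C)C)C(C)C | intermediate (not isolated)
24 | (2R,3S)-2-[3-methoxy-4-(methoxymethoxy)phenyl]-3,5-bis[(TIPS-oxy)methyl]-2,3-dihydro-1-benzofuran-7-ol | COCOc1ccc(cc1OC)[C@@H]1Oc2c(O)cc(CO[Si](C(C)C)(C(C)C)C(C)C)cc2[C@H]1CO[Si](C(C)C)(C(C)C)C(C)C | intermediate
25 | (2R,3S)-7-methoxy-2-[3-methoxy-4-(methoxymethoxy)phenyl]-3,5-bis[(TIPS-oxy)methyl]-2,3-dihydro-1-benzofuran | COCOc1ccc(cc1OC)[C@@H]1Oc2c(OC)cc(CO[Si](C(C)C)(C(C)C)C(C)C)cc2[C@H]1CO[Si](C(C)C)(C(C)C)C(C)C | intermediate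
26 | [(2R,3S)-3-(hydroxymethyl)-7-methoxy-2-[3-methoxy-4-(methoxymethoxy)phenyl]-2,3-dihydro-1-benzofuran-5-yl]methanol | COCOc1ccc(cc1OC)[C@@H]1Oc2c(OC)cc(CO)cc2[C@H]1CO | intermediate
27 | (2R,3S)-3-(hydroxymethyl)-7-methoxy-2-[3-methoxy-4-(methoxymethoxy)phenyl]-2,3-dihydro-1-benzofuran-5-carbaldehyde | COCOc1ccc(cc1OC)[C@@H]1Oc2c(OC)cc(C=O)cc2[C@H]1CO | intermediate
28 | (2E)-3-[(2R,3S)-3-(hydroxymethyl)-7-methoxy-2-[3-methoxy-4-(methoxymethoxy)phenyl]-2,3-dihydro-1-benzofuran-5-yl]prop-2-enal | COCOc1ccc(cc1OC)[C@@H]1Oc2c(OC)cc(/C=C/C=O)cc2[C@H]1CO | intermediate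
29 | balanophonin | COc1cc([C@@H]2Oc3c(OC)cc(/C=C/C=O)cc3[C@H]2CO)ccc1O | target

## Step count and risks

Total steps: 16. Longest linear sequence: 15 steps (1 to 29 through steps 1–5 and 7–16; step 6 is the side branch).

**Step 11 (key step).** The most likely failure is heterolysis of the benzylic C2–O1 bond once gold has made the alkynyl ether oxygen cationic, because ring A stabilises the benzylic cation. Thermal retro-ene loss of ketene through the activated C3–H, and hydration of the alkynyl ether by trace water, are the other losses. Arene-oxide opening may also be less clean than in the known cases because the furan has no substituent on the carbon that becomes C6. The fallback sets out from auxiliary 7 and aldehyde 11 and rejoins the route at 29; it buys ring B as an arene and closes O1–C2 instead.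
- Commercial 5-bromo-2-hydroxy-3-methoxybenzaldehyde F1 is protected (MOMCl, i-Pr2NEt) as 5-bromo-3-methoxy-2-(methoxymethoxy)benzaldehyde F2.
- F2 is homologated with TosMIC to the arylacetonitrile F3 and hydrolysed with KOH to the arylacetic acid F4.
- F4 is loaded onto 7 (t-BuCOCl, Et3N, LiCl) to give the imide F5.
- The same boron syn-aldol with 11 gives the adduct F6, and LiBH4 gives the diol F7.
- HCl in THF/MeOH removes both MOM groups and ionises the benzylic alcohol; the ring B phenol closes ring C under control by C3 to the trans bromide F8.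
- A Heck reaction of F8 with acrolein diethyl acetal (Pd(OAc)2, Bu4NOAc, K2CO3, KCl, DMF, 90 °C), followed by dilute HCl to hydrolyse the acetal, gives 29.

**Step 10.** The likely failures are fragmentation of the labile secondary benzylic alkynyl ether on warming or concentration, and silyl migration or elimination at the potassium alkoxide stage before the alkoxide is captured. The fallback sets out from alcohol 16 and rejoins at 20, hence 21, without ever forming the alkoxide. Alcohol 16 is formylated with acetic formic anhydride and pyridine to the formate F9. Dibromo-olefination of the formyl group with CBr4 and PPh3 (Corey–Fuchs type) gives the 2,2-dibromoethenyl ether F10. n-BuLi at –78 °C then effects elimination and bromine–lithium exchange to 20, which is protonated as in step 10.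

**Step 7.** The furyl-conjugated boron enolate is stabilised and the aldehyde is electron-rich, so slow addition, retro-aldol and epimerisation at the acidic α-furyl position may erode the diastereomeric purity. The fallback sets out from acid 6 and aldehyde 11 and rejoins at diol 15. Acid 6 is coupled (carbodiimide, DMAP) with (4R)-4-benzyl-1,3-thiazolidine-2-thione to give the N-acyl thiazolidinethione F11. Its chlorotitanium enolate (TiCl4, i-Pr2NEt, N-methylpyrrolidinone, CH2Cl2, –78 °C) adds to 11 in the same syn sense to give the adduct F12. NaBH4 in THF/EtOH removes the auxiliary under very mild conditions to give 15.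

**Step 3.** Elimination of sulfinic acid from the oxazoline to the oxazole, and base-induced degradation of the furaldehyde, may compete with the reductive cyanation. The fallback sets out from aldehyde 3 and rejoins at acid 6. A Wittig reaction with (methoxymethyl)triphenylphosphonium chloride and KOt-Bu gives the enol ether F13 as an E/Z mixture. Mild aqueous formic acid hydrolyses it to the furylacetaldehyde F14. Pinnick oxidation (NaClO2, NaH2PO4, 2-methylbut-2-ene) gives 6.

**Step 15.** The product enal can react again with the ylide, and the electron-rich aldehyde reacts slowly, so over-homologation to the dienal may accompany incomplete conversion. The fallback sets out from aldehyde 27 and rejoins at 28. Horner–Wadsworth–Emmons olefination with triethyl phosphonoacetate (LiCl, DBU, MeCN) gives the (E)-cinnamate F15. Reduction with i-Bu2AlH at –78 °C gives the allylic alcohol F16. MnO2 oxidises the allylic alcohol, not the saturated one, to 28.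

## Further compounds

F1 | step 11 | 5-bromo-2-hydroxy-3-methoxybenzaldehyde (purchased) | COc1cc(Br)cc(C=O)c1O
F2 | step 11 | 5-bromo-3-methoxy-2-(methoxymethoxy)benzaldehyde | COCOc1c(OC)cc(Br)cc1C=O
F3 | step 11 | 2-[5-bromo-3-methoxy-2-(methoxymethoxy)phenyl]acetonitrile | COCOc1c(OC)cc(Br)cc1CC#N
F4 | step 11 | 2-[5-bromo-3-methoxy-2-(methoxymethoxy)phenyl]acetic acid | COCOc1c(OC)cc(Br)cc1CC(=O)O
F5 | step 11 | (4R)-4-benzyl-3-{2-[5-bromo-3-methoxy-2-(methoxymethoxy)phenyl]acetyl}-1,3-oxazolidin-2-one | COCOc1c(OC)cc(Br)cc1CC(=O)N1C(=O)OC[C@H]1Cc1ccccc1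
F6 | step 11 | (4R)-4-benzyl-3-[(2R,3R)-2-[5-bromo-3-methoxy-2-(methoxymethoxy)phenyl]-3-hydroxy-3-[3-methoxy-4-(methoxymethoxy)phenyl]propanoyl]-1,3-oxazolidin-2-one | COCOc1ccc(cc1OC)[C@H](O)[C@H](C(=O)N1C(=O)OC[C@H]1Cc1ccccc1)c1cc(Br)cc(OC)c1OCOC
F7 | step 11 | (1R,2S)-2-[5-bromo-3-methoxy-2-(methoxymethoxy)phenyl]-1-[3-methoxy-4-(methoxymethoxy)phenyl]propane-1,3-diol | COCOc1ccc(cc1OC)[C@H](O)[C@H](CO)c1cc(Br)cc(OC)c1OCOC
F8 | step 11 | 4-[(2R,3S)-5-bromo-3-(hydroxymethyl)-7-methoxy-2,3-dihydro-1-benzofuran-2-yl]-2-methoxyphenol | COc1cc([C@@H]2Oc3c(OC)cc(Br)cc3[C@H]2CO)ccc1O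
F9 | step 10 | formate ester of 16 | COCOc1ccc(cc1OC)[C@H](OC=O)[C@H](CO[Si](C(C)C)(C(C)C)C(C)C)c1cc(CO[Si](C(C)C)(C(C)C)C(C)C)co1
F10 | step 10 | 2,2-dibromoethenyl ether of 16 | COCOc1ccc(cc1OC)[C@H](OC=C(Br)Br)[C@H](CO[Si](C(C)C)(C(C)C)C(C)C)c1cc(CO[Si](C(C)C)(C(C)C)C(C)C)co1
F11 | step 7 | (4R)-4-benzyl-3-(2-{4-[(TIPS-oxy)methyl]furan-2-yl}acetyl)-1,3-thiazolidine-2-thione | O=C(Cc1cc(CO[Si](C(C)C)(C(C)C)C(C)C)co1)N1C(=S)SC[C@H]1Cc1ccccc1
F12 | step 7 | (2S,3R)-syn-aldol adduct of F11 and 11 | COCOc1ccc(cc1OC)[C@H](O)[C@H](C(=O)N1C(=S)SC[C@H]1Cc1ccccc1)c1cc(CO[Si](C(C)C)(C(C)C)C(C)C)co1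
F13 | step 3 | 2-(2-methoxyethenyl)-4-[(TIPS-oxy)methyl]furan (E/Z mixture) | COC=Cc1cc(CO[Si](C(C)C)(C(C)C)C(C)C)co1
F14 | step 3 | 2-{4-[(TIPS-oxy)methyl]furan-2-yl}acetaldehyde | O=CCc1cc(CO[Si](C(C)C)(C(C)C)C(C)C)co1
F15 | step 15 | ethyl (2E)-3-[(2R,3S)-3-(hydroxymethyl)-7-methoxy-2-[3-methoxy-4-(methoxymethoxy)phenyl]-2,3-dihydro-1-benzofuran-5-yl]prop-2-enoate | COCOc1ccc(cc1OC)[C@@H]1Oc2c(OC)cc(/C=C/C(=O)OCC)cc2[C@H]1CO
F16 | step 15 | (2E)-3-[(2R,3S)-3-(hydroxymethyl)-7-methoxy-2-[3-methoxy-4-(methoxymethoxy)phenyl]-2,3-dihydro-1-benzofuran-5-yl]prop-2-en-1-ol | COCOc1ccc(cc1OC)[C@@H]1Oc2c(OC)cc(/C=C/CO)cc2[C@H]1CO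
A1 | alternative 1 | trans-2-(pinacolboryl)-5-bromo-7-methoxy-2-[3-methoxy-4-(TIPS-oxy)phenyl]-3-[(TIPS-oxy)methyl]-2,3-dihydro-1-benzofuran | COc1cc([C@]2(B4OC(C)(C)C(C)(C)O4)Oc3c(OC)cc(Br)cc3[C@H]2CO[Si](C(C)C)(C(C)C)C(C)C)ccc1O[Si](C(C)C)(C(C)C)C(C)C
A2 | alternative 1 | 2-(5-bromo-7-methoxy-1-benzofuran-2-yl)-4,4,5,5-tetramethyl-1,3,2-dioxaborolane | COc1cc(Br)cc2cc(B3OC(C)(C)C(C)(C)O3)oc12
A3 | alternative 2 | methyl trans-5-bromo-7-methoxy-2-[3-methoxy-4-(pivaloyloxy)phenyl]-2,3-dihydro-1-benzofuran-3-carboxylate | COc1cc([C@@H]2Oc3c(OC)cc(Br)cc3[C@H]2C(=O)OC)ccc1OC(=O)C(C)(C)C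
A4 | alternative 2 | (2R)-6-bromo-8-methoxy-2-[3-methoxy-4-(pivaloyloxy)phenyl]-2,3-dihydro-4H-chromen-4-one | COc1cc([C@@H]2Oc3c(OC)cc(Br)cc3C(=O)C2)ccc1OC(=O)C(C)(C)C
A5 | alternative 3 | methyl trans-7-bromo-2-[3-methoxy-4-(methoxymethoxy)phenyl]-3-[(tert-butyldimethylsilyloxy)methyl]-2,3-dihydro-1-benzofuran-5-carboxylate | COc1cc([C@@H]2Oc3c(Br)cc(C(=O)OC)cc3[C@H]2CO[Si](C)(C)C(C)(C)C)ccc1OCOC
A6 | alternative 3 | trans-4-[(tert-butyldimethylsilyloxy)methyl]-5-[3-methoxy-4-(methoxymethoxy)phenyl]oxolan-2-one | COCOc1ccc(cc1OC)[C@@H]1OC(=O)C[C@H]1CO[Si](C)(C)C(C)(C)C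
A7 | alternative 3 | trimethylsilyl ketene acetal of A6 (2-trimethylsilyloxy-4,5-dihydrofuran) | COCOc1ccc(cc1OC)[C@@H]1OC(O[Si](C)(C)C)=C[C@H]1CO[Si](C)(C)C(C)(C)C
A8 | alternative 3 | methyl 3-bromo-2-oxo-2H-pyran-5-carboxylate | COC(=O)C1=COC(=O)C(Br)=C1
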